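Rings: A = methylcyclopentane carrying the exocyclic alkene, B = eight-membered ring, C = six-membered carbinol ring, D = isopropylcyclopentane.
Retrosynthesis: (1) put a helper ketone on the ring-C CH2 that lies between the angular-methyl carbon and the B/C fusion CH, and cut the CH2–CH2 bond of ring B (metathesis of two vinyl groups); (2) cut together the two bonds flanking the CH(CH3)–CH(fusion) pair, CH(CH3)–CH2 (vinyl anion) and fusion CH–C(OH) (aldol), which opens ring C to an acyclic 1,5-diketone; (3) cut the dienone carbonyl into a ring-A alkenyl iodide, CO and a ring-D alkylborane.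
Forward: ring A (zirconocene enyne cyclisation) and ring D (ring contraction of limonene, then a [2,3]-shift) are made separately and joined through CO; ring C closes in the key step, ring B by metathesis, and the helper ketone is then removed.
Enabling feature: with that carbonyl in place, the CH(CH3) carbon of ring B is the β-carbon and the fusion CH the α-carbon of a crotonyl ketone lying 1,5 to the carbinol carbon (a masked ketone), so conjugate addition at the β-carbon releases an enolate placed for a six-ring aldol; the (Z)-tetrasubstituted A/B alkene then holds the two vinyl groups together for the eight-ring closure.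
Stereochemistry: ring-A methyl centre from (R)-citronellene (relayed to the adjacent CH in the zirconacycle); isopropyl centre from (S)-limonene, relayed to the quaternary carbon ([2,3]-shift anti to isopropyl) and the D-ring fusion CH (hydroboration anti to isopropyl); CH(CH3) of ring B from (S)-BINAP; fusion CH and carbinol carbon from the chair aldol on the trans-hydrindane being formed.

Key step: step 16

Remark: the secondary carbinol centre made in step 11 (compounds 16–20, F7–F10) forms as a mixture of epimers and is left undefined in the SMILES; the oxidation of step 15 erases it.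

Step 1
Reactants: 1 (R)-β-citronellene [(3R)-3,7-dimethylocta-1,6-diene]
Product: 2 (4R)-4-methylhex-5-enal
Conditions: O3, CH2Cl2/MeOH, Sudan Red 7B indicator, −78 °C; then Me2S, −78 °C to rt
Reagents that add atoms: ozone, [O-][O+]=O
Why: Ozonolysis with reductive work-up should cleave the electron-rich trisubstituted alkene well before the monosubstituted vinyl group (the dye marks the end point), leaving the allylic methyl stereocentre from the chiral pool untouched.

Step 2
Reactants: 2 (4R)-4-methylhex-5-enal
Product: 3 (5R)-1,1-dibromo-5-methylhepta-1,6-diene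
Conditions: CBr4, PPh3, CH2Cl2, 0 °C
Reagents that add atoms: carbon tetrabromide, BrC(Br)(Br)Br
Why: Corey–Fuchs dibromo-olefination (Wittig reaction of the ylide Ph3P=CBr2 made in the flask) adds the carbon that becomes the alkyne terminus without touching the remote stereocentre.

Step 3
Reactants: 3 (5R)-1,1-dibromo-5-methylhepta-1,6-diene
Product: 5 (3R)-3-methyloct-1-en-6-yne, via lithium acetylide 4 (not isolated)
Conditions: n-BuLi (2.2 equiv), THF, −78 to 0 °C; then MeI, −78 °C to rt
Reagents that add atoms: iodomethane, CI
Why: Second stage of the Corey–Fuchs alkyne synthesis, in which bromine–lithium exchange and Fritsch–Buttenberg–Wiechell rearrangement give acetylide 4, whose C-methylation supplies the internal alkyne that the zirconocene cyclisation needs.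

Step 4
Reactants: 5 (3R)-3-methyloct-1-en-6-yne
Product: 7 (1Z,2S,3R)-1-(1-iodoethylidene)-2-(iodomethyl)-3-methylcyclopentane, via zirconacyclopentene 6 (not isolated)
Conditions: Cp2ZrCl2, n-BuLi (2 equiv), THF, −78 °C to rt; then I2, 0 °C to rt
Reagents that add atoms: iodine, II
Why: Zirconocene-mediated oxidative cyclisation of the 1,6-enyne (Cp2ZrBu2 as the source of divalent zirconocene) closes ring A with the allylic methyl group steering the new CH2Zr arm trans to itself in the reversibly formed metallacycle, and because zirconium and the ring CH share the five-membered metallacycle, iodinolysis with retention can only give the (Z)-alkenyl iodide.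

Step 5
Reactants: 7 (1Z,2S,3R)-1-(1-iodoethylidene)-2-(iodomethyl)-3-methylcyclopentane
Product: 8 (1S,2Z,5R)-2-(1-iodoethylidene)-5-methylcyclopentane-1-carbaldehyde
Conditions: DMSO, NaHCO3, 110 °C
Reagents that add atoms: dimethyl sulfoxide, CS(C)=O
Why: Kornblum oxidation (SN2 attack of the DMSO oxygen on the primary iodide, then base-induced collapse of the alkoxysulfonium salt) should give the aldehyde while the alkenyl iodide is inert, and the enolisable α-centre can only drift toward the wanted, more stable 1,5-trans arrangement.

Step 6
Reactants: 9 (S)-limonene [(4S)-1-methyl-4-(prop-1-en-2-yl)cyclohex-1-ene]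
Product: 10 (S)-p-menth-1-ene [(4S)-1-methyl-4-(propan-2-yl)cyclohex-1-ene]
Conditions: H2 (1 atm), RhCl(PPh3)3 (cat.), benzene/EtOH, rt
Reagents that add atoms: none
Why: RhCl(PPh3)3 hydrogenates the 1,1-disubstituted isopropenyl alkene far faster than the trisubstituted ring alkene (chemoselective homogeneous hydrogenation), and the stereocentre is not involved.

Step 7
Reactants: 10 (S)-p-menth-1-ene
Product: 11 (3S)-6-oxo-3-(propan-2-yl)heptanal
Conditions: O3, CH2Cl2/MeOH, −78 °C; then Me2S
Reagents that add atoms: ozone, [O-][O+]=O
Why: Ozonolysis with reductive work-up opens the ring alkene to the keto aldehyde, whose isopropyl-bearing centre is β to the aldehyde and cannot epimerise.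

Step 8
Reactants: 11 (3S)-6-oxo-3-(propan-2-yl)heptanal
Product: 12 (5R)-2-methyl-5-(propan-2-yl)cyclopent-1-ene-1-carbaldehyde
Conditions: piperidine, AcOH (cat.), benzene, reflux with water removal
Reagents that add atoms: none
Why: Intramolecular aldol condensation through the piperidine enamine of the aldehyde, which attacks the methyl ketone (5-exo closure) and dehydrates to the tetrasubstituted enal, so the aldehyde carbon stays exocyclic next to the isopropyl-bearing centre.

Step 9
Reactants: 12 (5R)-2-methyl-5-(propan-2-yl)cyclopent-1-ene-1-carbaldehyde
Product: 13 [(5R)-2-methyl-5-(propan-2-yl)cyclopent-1-en-1-yl]methanol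
Conditions: NaBH4, CeCl3·7H2O, MeOH, 0 °C
Reagents that add atoms: none
Why: Luche reduction should give clean 1,2-reduction of the hindered enal to the allylic alcohol.

Step 10
Reactants: 13 [(5R)-2-methyl-5-(propan-2-yl)cyclopent-1-en-1-yl]methanol
Product: 14 (3R)-2-[(but-2-yn-1-yloxy)methyl]-1-methyl-3-(propan-2-yl)cyclopent-1-ene
Conditions: NaH, 1-bromobut-2-yne, Bu4NI (cat.), THF, 0 °C to rt
Reagents that add atoms: 1-bromobut-2-yne, CC#CCBr
Why: Williamson etherification of the allylic alkoxide with the reactive propargylic bromide.

Step 11
Reactants: 14 (3R)-2-[(but-2-yn-1-yloxy)methyl]-1-methyl-3-(propan-2-yl)cyclopent-1-ene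
Product: 16 1-[(1S,3R)-1-methyl-2-methylidene-3-(propan-2-yl)cyclopentyl]but-2-yn-1-ol (carbinol epimers), via lithiated ether 15 (not isolated)
Conditions: n-BuLi, THF, −78 to −40 °C; NH4Cl (aq)
Reagents that add atoms: none
Why: [2,3]-Wittig rearrangement, in which the propargylic α-oxy carbanion 15 adds through a five-membered envelope transition state to the methyl-bearing alkene carbon on the face opposite the neighbouring isopropyl group (the O–CH unit would otherwise clash with it), creating the quaternary carbon with its new carbon arm trans to isopropyl and leaving the exocyclic methylene.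

Step 12
Reactants: 16 1-[(1S,3R)-1-methyl-2-methylidene-3-(propan-2-yl)cyclopentyl]but-2-yn-1-ol
Product: 17 (2E)-1-[(1S,3R)-1-methyl-2-methylidene-3-(propan-2-yl)cyclopentyl]but-2-en-1-ol (carbinol epimers)
Conditions: NaAlH2(OCH2CH2OCH3)2, THF, 0 °C to rt
Reagents that add atoms: none
Why: Alkoxide-directed trans-hydroalumination of the propargylic alcohol gives only the (E)-allylic alcohol, and the isolated 1,1-disubstituted alkene is not reduced.

Step 13
Reactants: 17 the (E)-allylic alcohol of ring D and 8 the ring-A iodo aldehyde
Product: 19 keto aldehyde in which a new (Z)-α-methyl enone carbonyl links ring A (formyl group still on the adjacent ring CH) to the CH2 arm of ring D (CH2 arm cis to angular methyl and isopropyl; 1-hydroxybut-2-enyl arm trans), via B-alkyl-9-BBN adduct 18 (not isolated)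
Conditions: 9-BBN (2.1 equiv), THF, 0 °C to rt; then 8, Pd(PPh3)4 (5 mol %), K3PO4 (aq), CO (1 atm), THF/DMF, rt to 50 °C
Reagents that add atoms: carbon monoxide, [C-]#[O+]
Why: 9-BBN hydroborates the exocyclic methylene (boron at CH2) far faster than the (E)-disubstituted alkene and should deliver hydrogen to the ring carbon from the face opposite the isopropyl and pseudo-axial methyl groups, which sets the D-ring fusion CH, and the B-alkyl group is then transferred to the acylpalladium formed from zerovalent palladium, alkenyl iodide 8 and CO (carbonylative Suzuki–Miyaura coupling with retention of alkene geometry), ring A carrying an aldehyde and not a vinyl group at this stage so that no alkene is available for cyclic acylpalladation.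

Step 14
Reactants: 19 keto aldehyde
Product: 20 keto alcohol in which the formyl group has become a vinyl group
Conditions: Ph3PCH3Br, KOtBu, THF, 0 °C
Reagents that add atoms: methyltriphenylphosphonium bromide, C[P+](c1ccccc1)(c1ccccc1)c1ccccc1.[Br-]
Why: Wittig methylenation is selective for the aldehyde over the hindered tetrasubstituted enone carbonyl, and the non-stabilised ylide adds faster than it enolises the α-centre.

Step 15
Reactants: 20 keto alcohol
Product: 21 acyclic 1,5-diketone (bis-enone) carrying the (E)-crotonyl ketone on the quaternary ring-D carbon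
Conditions: Dess–Martin periodinane, NaHCO3, CH2Cl2, 0 °C to rt
Reagents that add atoms: none
Why: Dess–Martin oxidation of the secondary allylic alcohol gives the (E)-crotonyl ketone under neutral buffered conditions that leave the 1,5-diketone uncyclised, and it erases the uncontrolled carbinol centre.

Step 16
Reactants: 21 bis-enone
Product: 23 ring-C aldol (β-hydroxy ketone with axial tertiary hydroxyl and equatorial alkenyl on the carbinol carbon and equatorial but-3-en-2-yl on the fusion CH; rings C/D trans-fused), via rhodium enolate 22 (not isolated)
Conditions: CH2=CHBF3K (2 equiv), [Rh(cod)Cl]2 (2.5 mol %), (S)-BINAP (6 mol %), KOH (0.2 equiv), dioxane/H2O (10:1), 80 °C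
Reagents that add atoms: potassium vinyltrifluoroborate, C=C[B-](F)(F)F.[K+]
Why: The vinyl group passes from boron to the monovalent rhodium–(S)-BINAP hydroxide, the (E)-crotonyl C=C bond inserts into the Rh–vinyl bond (first C–C bond, at the β-carbon), and the resulting (Z)-rhodium enolate 22 adds to the ketone five atoms away (second C–C bond) before hydrolysis releases the catalyst, while any enolate protonated first re-enters through the reversible KOH-mediated aldol. The closest known reaction type is the rhodium–BINAP-catalysed tandem conjugate addition–aldol cyclisation of keto-enones with organoboron reagents, together with the rhodium-catalysed 1,4-addition of potassium vinyltrifluoroborate to enones. Ring C closes in the 6-(enolendo)-exo-trig mode and no other ring forms in this step. The CH(CH3) centre is set by the catalyst, since by the quadrant model for (E)-enones (S)-BINAP delivers vinyl to the Re face of the β-carbon and the remote substrate centres exert little bias; the fusion CH follows from the (Z)-enolate of the s-cis tert-alkyl enone and is in any case equilibrated to the equatorial side chain; the carbinol centre follows from the chair transition state on the trans-hydrindane being formed, with the metal-bridged ketone oxygen axial and the bulky alkenyl group equatorial. The step needs chemoselectivity for the crotonyl enone over the second enone and the vinyl group, which the tetrasubstituted ring-A enone secures by being inert to carbometalation, and regioselective enolate formation, which is secured because the crotonyl carbonyl carries a quaternary carbon on its other side.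

Step 17
Reactants: 23 ring-C aldol
Product: 25 tetracyclic β-hydroxy ketone (the target with a ketone on the ring-C CH2 next to the angular-methyl carbon), via cyclooctadienone 24 (not isolated)
Conditions: second-generation Grubbs catalyst (5 mol %), ClCH2CH2Cl (2 mM), 60 °C; then H2 (7 atm), 60 °C
Reagents that add atoms: none
Why: Ring-closing metathesis of the two vinyl groups should close ring B as the (Z)-cyclooctene because the trans-diequatorial attachment to ring C and the (Z)-tetrasubstituted alkene hold the olefin termini close (an eight-ring metathesis across such an alkene is a precedented reaction type), and the ruthenium hydride formed under H2 then saturates only the new disubstituted alkene (tandem metathesis–hydrogenation), which creates no stereocentre.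

Step 18
Reactants: 25 tetracyclic β-hydroxy ketone
Product: 26 1,3-anti diol (new secondary hydroxyl equatorial)
Conditions: Me4NBH(OAc)3, MeCN/AcOH, −20 °C to rt
Reagents that add atoms: none
Why: Evans–Saksena reduction, in which the tertiary hydroxyl binds the acetoxyborohydride and delivers hydride to the hindered ketone from its own axial face, giving the anti diol whose equatorial secondary hydroxyl cannot bridge to the axial tertiary one.

Step 19
Reactants: 26 1,3-anti diol
Product: 27 O-(imidazol-1-ylthiocarbonyl) derivative of the secondary hydroxyl
Conditions: 1,1'-thiocarbonyldiimidazole, DMAP (cat.), ClCH2CH2Cl, 70 °C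
Reagents that add atoms: 1,1'-thiocarbonyldiimidazole, S=C(n1ccnc1)n1ccnc1
Why: Thioacylation should take place only at the secondary hydroxyl, since the tertiary allylic one is too hindered and the anti, trans-fused arrangement excludes a cyclic thiocarbonate.

Step 20
Reactants: 27 thiocarbonylimidazolide
Product: 28 target
Conditions: Bu3SnH, AIBN (cat.), toluene, 110 °C
Reagents that add atoms: none
Why: Barton–McCombie radical deoxygenation removes the helper oxygen, the secondary radical being simply reduced by the stannane (no β-leaving group and only a disfavoured 5-endo path to the alkene), and no stereocentre is touched.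

Compound list
1 | (R)-β-citronellene | CC(C)=CCC[C@@H](C)C=C | starting material
2 | (4R)-4-methylhex-5-enal | O=CCC[C@@H](C)C=C | intermediate
3 | (5R)-1,1-dibromo-5-methylhepta-1,6-diene | BrC(Br)=CCC[C@@H](C)C=C | intermediate
4 | lithium acetylide of (3R)-3-methylhept-1-en-6-yne | [Li]C#CCC[C@@H](C)C=C | intermediate (not isolated)
5 | (3R)-3-methyloct-1-en-6-yne | CC#CCC[C@@H](C)C=C | intermediate
6 | bis(cyclopentadienyl)zirconacyclopentene fused to ring A (Zr on the methyl-bearing alkenyl carbon and on the ring CH2; ring methyl trans to CH2Zr; cyclopentadienyl ligands drawn σ-bonded) | CC1=C2CC[C@@H](C)[C@@H]2C[Zr]1(C3C=CC=C3)C3C=CC=C3 | intermediate (not isolated)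
7 | (1Z,2S,3R)-1-(1-iodoethylidene)-2-(iodomethyl)-3-methylcyclopentane | IC[C@H]1[C@H](C)CC/C1=C(\C)I | intermediate
8 | (1S,2Z,5R)-2-(1-iodoethylidene)-5-methylcyclopentane-1-carbaldehyde | O=C[C@H]1[C@H](C)CC/C1=C(\C)I | intermediate
9 | (S)-limonene | CC1=CC[C@H](CC1)C(C)=C | starting material
10 | (S)-p-menth-1-ene | CC1=CC[C@H](CC1)C(C)C | intermediate
11 | (3S)-6-oxo-3-(propan-2-yl)heptanal | O=CC[C@H](CCC(C)=O)C(C)C | intermediate
12 | (5R)-2-methyl-5-(propan-2-yl)cyclopent-1-ene-1-carbaldehyde | CC1=C(C=O)[C@@H](C(C)C)CC1 | intermediate
13 | [(5R)-2-methyl-5-(propan-2-yl)cyclopent-1-en-1-yl]methanol | CC1=C(CO)[C@@H](C(C)C)CC1 | intermediate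
14 | (3R)-2-[(but-2-yn-1-yloxy)methyl]-1-methyl-3-(propan-2-yl)cyclopent-1-ene | CC1=C(COCC#CC)[C@@H](C(C)C)CC1 | intermediate
15 | ether 14 lithiated at the propargylic O–CH2 carbon | CC1=C(COC([Li])C#CC)[C@@H](C(C)C)CC1 | intermediate (not isolated)
16 | 1-[(1S,3R)-1-methyl-2-methylidene-3-(propan-2-yl)cyclopentyl]but-2-yn-1-ol (carbinol epimers) | CC#CC(O)[C@@]1(C)CC[C@H](C(C)C)C1=C | intermediate
17 | (2E)-1-[(1S,3R)-1-methyl-2-methylidene-3-(propan-2-yl)cyclopentyl]but-2-en-1-ol (carbinol epimers) | C/C=C/C(O)[C@@]1(C)CC[C@H](C(C)C)C1=C | intermediate
18 | B-alkyl-9-BBN adduct of 17 (boron on the ring CH2 arm, cis to angular methyl and isopropyl; hydroxyl as its 9-BBN borinate) | C/C=C/C(OB3C4CCCC3CCC4)[C@@]1(C)CC[C@H](C(C)C)[C@@H]1CB3C4CCCC3CCC4 | intermediate (not isolated)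
19 | keto aldehyde: (Z)-α-methyl enone carbonyl linking ring A (formyl on the adjacent ring CH, trans to ring methyl) to the CH2 arm of ring D; ring D carries the (E)-1-hydroxybut-2-enyl arm on its quaternary carbon | O=C[C@H]1[C@H](C)CC/C1=C(\C)C(=O)C[C@H]2[C@@H](C(C)C)CC[C@]2(C)C(O)/C=C/C | intermediate
20 | keto alcohol: as 19 with vinyl in place of formyl | C=C[C@H]1[C@H](C)CC/C1=C(\C)C(=O)C[C@H]2[C@@H](C(C)C)CC[C@]2(C)C(O)/C=C/C | intermediate
21 | bis-enone: as 20 with the (E)-crotonyl ketone in place of the allylic alcohol | C=C[C@H]1[C@H](C)CC/C1=C(\C)C(=O)C[C@H]2[C@@H](C(C)C)CC[C@]2(C)C(=O)/C=C/C | intermediate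
22 | O-bound (Z)-rhodium enolate of the conjugate vinyl adduct of 21 (BINAP ligand not drawn) | C=C[C@H]1[C@H](C)CC/C1=C(\C)C(=O)C[C@H]2[C@@H](C(C)C)CC[C@]2(C)/C(O[Rh])=C/[C@@H](C)C=C | intermediate (not isolated)
23 | ring-C aldol: trans-hydrindanone with axial tertiary hydroxyl and the (Z)-ring-A alkenyl group on the carbinol carbon, and the (S)-but-3-en-2-yl group on the adjacent CH | C=C[C@H]1[C@H](C)CC/C1=C(\C)[C@@]2(O)C[C@H]3[C@@H](C(C)C)CC[C@]3(C)C(=O)[C@@H]2[C@@H](C)C=C | intermediate
24 | tetracyclic cyclooctadienone: ring B closed with a (Z)-disubstituted alkene between the two former vinyl carbons | C/C1=C2\CC[C@@H](C)[C@@H]2/C=C\[C@H](C)[C@H]2C(=O)[C@@]3(C)CC[C@H](C(C)C)[C@@H]3C[C@]12O | intermediate (not isolated)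
25 | tetracyclic β-hydroxy ketone (target skeleton with the helper ketone in ring C) | C/C1=C2\CC[C@@H](C)[C@@H]2CC[C@H](C)[C@H]2C(=O)[C@@]3(C)CC[C@H](C(C)C)[C@@H]3C[C@]12O | intermediate
26 | 1,3-anti diol (equatorial secondary hydroxyl in ring C) | C/C1=C2\CC[C@@H](C)[C@@H]2CC[C@H](C)[C@H]2[C@H](O)[C@@]3(C)CC[C@H](C(C)C)[C@@H]3C[C@]12O | intermediate
27 | O-(imidazol-1-ylthiocarbonyl) derivative of 26 at the secondary hydroxyl | C/C1=C2\CC[C@@H](C)[C@@H]2CC[C@H](C)[C@H]2[C@H](OC(=S)n4ccnc4)[C@@]3(C)CC[C@H](C(C)C)[C@@H]3C[C@]12O | intermediate
28 | target | C/C1=C2\CC[C@@H](C)[C@@H]2CC[C@H](C)[C@H]2C[C@@]3(C)CC[C@H](C(C)C)[C@@H]3C[C@]12O | target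

Total step count: 20. Longest linear sequence: 15 steps (steps 6–20, from (S)-limonene); the ring-A branch (steps 1–5) joins at step 13.

Steps most likely to fail

Step 16. The aldol may be thermodynamically unfavourable or reverse at the hindered, conjugated ketone; facial selectivity at the β-carbon may erode because the s-cis tert-alkyl enone binds differently from model enones; and the enolate of the other ketone may undergo base-mediated Michael addition to the crotonyl unit. The fallback separates the two bond formations and makes the aldol irreversible. It sets out from 21: (CH2=CH)2CuLi with Me3SiCl in THF at −78 °C should give the (Z)-trimethylsilyl enol ether of the conjugate adduct F1 (the epimer at the new methyl-bearing centre is removed by chromatography if needed). TiCl4 in CH2Cl2 at −78 °C should then close ring C by an intramolecular Mukaiyama aldol, and the route is rejoined at 23.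

Step 11. The [2,3]-shift onto the fully substituted alkene carbon may be slow, which would let the [1,2]-shift or propargyl–allenyl isomerisation of the anion compete, and facial selectivity at the new quaternary carbon may be incomplete. The fallback uses an unstabilised carbanion that rearranges fast at low temperature and builds the side chain afterwards. It sets out from 13: KH and Bu3SnCH2I give the tributylstannylmethyl ether F2. n-BuLi in THF at −78 °C (tin–lithium exchange, Still–Wittig [2,3]-shift) should give the hydroxymethyl compound F3 with the quaternary carbon and the exocyclic methylene. Dess–Martin periodinane gives the aldehyde F4, and (E)-prop-1-enyllithium (from (E)-1-bromoprop-1-ene and t-BuLi) in THF at −78 °C returns the route at 17.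

Step 13. Transfer of the β-branched alkyl group from boron to the hindered acylpalladium may be slow, so that direct (CO-free) coupling, protodeboronation, or base-induced epimerisation and self-condensation of the aldehyde take over. The fallback joins the fragments with organolithium chemistry and sets out from 8 and 17. On the ring-A side, Ph3P=CH2 converts 8 into the (Z)-iodo diene F5, and t-BuLi followed by ClC(=O)N(OMe)Me gives the Weinreb amide F6. On the ring-D side, t-BuMe2SiOTf with 2,6-lutidine converts 17 into the silyl ether F7; 9-BBN then H2O2/NaOH gives the primary alcohol F8; and I2/PPh3/imidazole gives the iodide F9. Lithiation of F9 with t-BuLi at −78 °C and addition to F6 should give the silyl-protected enone F10, and HF·pyridine returns the route at 20.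

Further compounds
F1 | step 16 | (Z)-trimethylsilyl enol ether of the conjugate vinyl adduct of 21 | C=C[C@H]1[C@H](C)CC/C1=C(\C)C(=O)C[C@H]2[C@@H](C(C)C)CC[C@]2(C)/C(O[Si](C)(C)C)=C/[C@@H](C)C=C
F2 | step 11 | tributylstannylmethyl ether of 13 | CCCC[Sn](CCCC)(CCCC)COCC1=C(C)CC[C@@H]1C(C)C
F3 | step 11 | [(1S,3R)-1-methyl-2-methylidene-3-(propan-2-yl)cyclopentyl]methanol | OC[C@@]1(C)CC[C@H](C(C)C)C1=C
F4 | step 11 | (1S,3R)-1-methyl-2-methylidene-3-(propan-2-yl)cyclopentane-1-carbaldehyde | O=C[C@@]1(C)CC[C@H](C(C)C)C1=C
F5 | step 13 | (Z)-iodo diene: 8 with vinyl in place of formyl | C=C[C@H]1[C@H](C)CC/C1=C(\C)I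
F6 | step 13 | (Z)-N-methoxy-N-methyl amide from F5 (amide carbonyl in place of iodine) | C=C[C@H]1[C@H](C)CC/C1=C(\C)C(=O)N(C)OC
F7 | step 13 | tert-butyldimethylsilyl ether of 17 | C/C=C/C(O[Si](C)(C)C(C)(C)C)[C@@]1(C)CC[C@H](C(C)C)C1=C
F8 | step 13 | primary alcohol from hydroboration–oxidation of F7 | C/C=C/C(O[Si](C)(C)C(C)(C)C)[C@@]1(C)CC[C@H](C(C)C)[C@@H]1CO
F9 | step 13 | primary iodide from F8 | C/C=C/C(O[Si](C)(C)C(C)(C)C)[C@@]1(C)CC[C@H](C(C)C)[C@@H]1CI
F10 | step 13 | tert-butyldimethylsilyl ether of 20 | C=C[C@H]1[C@H](C)CC/C1=C(\C)C(=O)C[C@H]2[C@@H](C(C)C)CC[C@]2(C)C(O[Si](C)(C)C(C)(C)C)/C=C/C
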